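Numbering: naphthalene C1 carries the 3,4,5-trimethoxyphenyl ring C, C2 and C3 carry the methyls, C6 the OH and C7 the OMe. Ring A is C4a-C5-C6-C7-C8-C8a and ring B is C1-C2-C3-C4-C4a-C8a.
Feature used: the C3=C4 edge of ring B is a trisubstituted olefin conjugated to ring A (C4-H on C4a, CH3 on C3). C1 can stand as a tertiary diaryl carbinol next to a C2-H, so ring B equals a 1,2-dihydronaphthalen-1-ol minus water.
Disconnections, backwards: C6 O-benzyl; water across C1/C2; C3=C4 (ring-closing metathesis of a ring A vinyl group with an isopropenyl group); C1-C2 (gamma-selective allylzinc addition bringing C2, C3 and both methyls); C4a-C4 (Suzuki vinylation); C1-ring C (Grignard addition, oxidation).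
Ring order: rings A and C are purchased. Ring B is the only ring built; it closes in step 6 and becomes aromatic in step 7.

Key step: step 6

Remark: 5, 11 and 12 are racemic, and 11 and 12 are carried as C1/C2 diastereomer mixtures because both centres become sp2 in step 7 and the target is achiral; 9 is taken as purchasable, and its olefin geometry is irrelevant because the derived allylzinc 10 is fluxional.

Step 1
Reactants: 1 6-bromovanillin (2-bromo-4-hydroxy-5-methoxybenzaldehyde)
Product: 2 4-(benzyloxy)-2-bromo-5-methoxybenzaldehyde
Conditions: BnBr, K2CO3, DMF, rt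
Reagents that add atoms: benzyl bromide, BrCc1ccccc1
Why: Williamson ether synthesis, in which the phenol (acidified by the para formyl group) is deprotonated by K2CO3 and displaces bromide from benzyl bromide by SN2, while the aldehyde and aryl bromide stay inert and the C6 oxygen is masked for the organometallic steps.

Step 2
Reactants: 2 4-(benzyloxy)-2-bromo-5-methoxybenzaldehyde; 3 5-bromo-1,2,3-trimethoxybenzene
Product: 5 [4-(benzyloxy)-2-bromo-5-methoxyphenyl](3,4,5-trimethoxyphenyl)methanol (racemic), via 3,4,5-trimethoxyphenylmagnesium bromide 4 (not isolated)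
Conditions: 3, Mg turnings, cat. I2, THF, reflux; then 2, THF, 0 °C to rt; sat. aq NH4Cl
Reagents that add atoms: none
Why: Grignard addition, in which the arylmagnesium bromide attacks the non-enolisable aldehyde far faster than it can exchange with the aryl bromide of 2 at 0 °C, and the new carbinol centre forms racemic, which does not matter because step 3 oxidises it.

Step 3
Reactants: 5 [4-(benzyloxy)-2-bromo-5-methoxyphenyl](3,4,5-trimethoxyphenyl)methanol
Product: 6 [4-(benzyloxy)-2-bromo-5-methoxyphenyl](3,4,5-trimethoxyphenyl)methanone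
Conditions: activated MnO2 (excess), CH2Cl2, rt
Reagents that add atoms: none
Why: Benzylic alcohol oxidation with MnO2, a mild heterogeneous oxidant that takes the doubly benzylic secondary alcohol to the ketone and leaves the aryl bromide, benzyl ether and methyl ethers untouched.

Step 4
Reactants: 6 [4-(benzyloxy)-2-bromo-5-methoxyphenyl](3,4,5-trimethoxyphenyl)methanone; 7 potassium vinyltrifluoroborate
Product: 8 [4-(benzyloxy)-2-ethenyl-5-methoxyphenyl](3,4,5-trimethoxyphenyl)methanone
Conditions: PdCl2(dppf)·CH2Cl2 (5 mol %), Cs2CO3 (3 equiv), THF/H2O 9:1, 80 °C, sealed vessel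
Reagents that add atoms: none
Why: Suzuki-Miyaura coupling of an organotrifluoroborate, in which oxidative addition of zerovalent palladium into the C-Br bond is helped by the ortho aroyl group, 7 passes its vinyl group to palladium under the aqueous base, and reductive elimination forms the C4a-C4 bond without touching the ketone.

Step 5
Reactants: 8 [4-(benzyloxy)-2-ethenyl-5-methoxyphenyl](3,4,5-trimethoxyphenyl)methanone; 9 (E)-1-bromo-2-methylbut-2-ene
Product: 11 1-[4-(benzyloxy)-2-ethenyl-5-methoxyphenyl]-2,3-dimethyl-1-(3,4,5-trimethoxyphenyl)but-3-en-1-ol (racemic mixture of diastereomers), via (2-methylbut-2-en-1-yl)zinc bromide 10 (not isolated)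
Conditions: 9, Zn dust, LiCl, THF, 0 °C; then 8, THF, -40 to 0 °C; sat. aq NH4Cl at 0 °C
Reagents that add atoms: none
Why: Allylzinc addition to a ketone in the SE2' mode, where a six-membered cyclic transition state bonds the methyl-bearing gamma carbon of 10 to C1 and shifts the double bond into the isopropenyl terminus, the ketone has no alpha hydrogen to enolise, the cold and prompt quench forestalls reversal of the addition, and the C1 and C2 stereocentres are deliberately left uncontrolled because step 7 erases both.

Step 6
Reactants: 11 1-[4-(benzyloxy)-2-ethenyl-5-methoxyphenyl]-2,3-dimethyl-1-(3,4,5-trimethoxyphenyl)but-3-en-1-ol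
Product: 12 6-(benzyloxy)-7-methoxy-2,3-dimethyl-1-(3,4,5-trimethoxyphenyl)-1,2-dihydronaphthalen-1-ol (racemic mixture of diastereomers)
Conditions: second-generation Grubbs catalyst (H2IMes)(PCy3)Cl2Ru=CHPh (5 mol %), degassed acid-free CH2Cl2 (0.005 M), 40 °C, argon stream
Reagents that add atoms: none
Why: Ring-closing olefin metathesis by the Chauvin mechanism: after PCy3 dissociates, the ruthenium alkylidene exchanges with the monosubstituted ring A vinyl group (the only olefin it engages readily), and the resulting ring A benzylidene adds intramolecularly across the isopropenyl C3=CH2 to a ruthenacyclobutane whose cycloreversion delivers the C3=C4 bond and Ru=CH2, which reloads on the next styrene with release of ethylene. The closest known reaction type is the closure of 1-(2-vinylaryl)but-3-en-1-ols to 1,2-dihydronaphthalen-1-ols with this catalyst class, which also accepts 1,1-disubstituted partners and free hydroxyl groups. Ring B closes as a six-membered carbocycle from a 1,7-diene whose tether (C4a and C8a fixed ortho on ring A, quaternary C1, branched C2) already holds the two olefins close together, so the closure has a strong conformational bias. No stereocentre is created or touched: C1 and C2 pass through as the diastereomer mixture and both vanish in step 7. The selectivity needed is ring closure over intermolecular styrene homocoupling, and it is secured by the six-membered ring size, by the inability of the 1,1-disubstituted olefin to homodimerise, by the 0.005 M dilution and by sweeping out ethylene. Acid-free solvent keeps the ionisable C1 carbinol intact until the ring is closed, and any loss of water from 12 after closure would only anticipate step 7.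

Step 7
Reactants: 12 6-(benzyloxy)-7-methoxy-2,3-dimethyl-1-(3,4,5-trimethoxyphenyl)-1,2-dihydronaphthalen-1-ol
Product: 13 6-(benzyloxy)-7-methoxy-2,3-dimethyl-1-(3,4,5-trimethoxyphenyl)naphthalene
Conditions: p-TsOH·H2O (5 mol %), CH2Cl2, rt
Reagents that add atoms: none
Why: Acid-catalysed E1 dehydration, in which loss of water gives a C1 cation stabilised by ring C and by the C6 benzyloxy group para to C8a, and loss of the C2 proton is driven by aromatisation of ring B, so both diastereomers converge on one naphthalene while the benzyl ether survives the catalytic acid.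

Step 8
Reactants: 13 6-(benzyloxy)-7-methoxy-2,3-dimethyl-1-(3,4,5-trimethoxyphenyl)naphthalene
Product: 14 CNP0280611.0, 3-methoxy-6,7-dimethyl-5-(3,4,5-trimethoxyphenyl)naphthalen-2-ol (C6-OH, C7-OMe in route numbering)
Conditions: H2 (1 atm), 10% Pd/C, EtOAc/EtOH, rt
Reagents that add atoms: none
Why: Catalytic hydrogenolysis of a benzyl aryl ether, which cleaves the benzylic C-O bond at ambient pressure while the naphthalene core and the aryl methyl ethers are not reduced under these conditions.

Compound list
1 | 6-bromovanillin (2-bromo-4-hydroxy-5-methoxybenzaldehyde) | O=Cc1cc(OC)c(O)cc1Br | starting material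
2 | 4-(benzyloxy)-2-bromo-5-methoxybenzaldehyde | O=Cc1cc(OC)c(OCc2ccccc2)cc1Br | intermediate
3 | 5-bromo-1,2,3-trimethoxybenzene | COc1cc(Br)cc(OC)c1OC | starting material
4 | 3,4,5-trimethoxyphenylmagnesium bromide (not isolated) | COc1cc([Mg]Br)cc(OC)c1OC | intermediate
5 | [4-(benzyloxy)-2-bromo-5-methoxyphenyl](3,4,5-trimethoxyphenyl)methanol, racemic | OC(c1cc(OC)c(OC)c(OC)c1)c1cc(OC)c(OCc2ccccc2)cc1Br | intermediate
6 | [4-(benzyloxy)-2-bromo-5-methoxyphenyl](3,4,5-trimethoxyphenyl)methanone | O=C(c1cc(OC)c(OC)c(OC)c1)c1cc(OC)c(OCc2ccccc2)cc1Br | intermediate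
7 | potassium vinyltrifluoroborate | C=C[B-](F)(F)F.[K+] | starting material
8 | [4-(benzyloxy)-2-ethenyl-5-methoxyphenyl](3,4,5-trimethoxyphenyl)methanone | C=Cc1cc(OCc2ccccc2)c(OC)cc1C(=O)c1cc(OC)c(OC)c(OC)c1 | intermediate
9 | (E)-1-bromo-2-methylbut-2-ene | C/C=C(\C)CBr | starting material
10 | (2-methylbut-2-en-1-yl)zinc bromide (not isolated, fluxional) | C/C=C(\C)C[Zn]Br | intermediate
11 | 1-[4-(benzyloxy)-2-ethenyl-5-methoxyphenyl]-2,3-dimethyl-1-(3,4,5-trimethoxyphenyl)but-3-en-1-ol, racemic diastereomer mixture (centres unspecified) | C=Cc1cc(OCc2ccccc2)c(OC)cc1C(O)(c1cc(OC)c(OC)c(OC)c1)C(C)C(C)=C | intermediate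
12 | 6-(benzyloxy)-7-methoxy-2,3-dimethyl-1-(3,4,5-trimethoxyphenyl)-1,2-dihydronaphthalen-1-ol, racemic diastereomer mixture (centres unspecified) | CC1=Cc2cc(OCc3ccccc3)c(OC)cc2C(O)(c2cc(OC)c(OC)c(OC)c2)C1C | intermediate
13 | 6-(benzyloxy)-7-methoxy-2,3-dimethyl-1-(3,4,5-trimethoxyphenyl)naphthalene | COc1cc2c(-c3cc(OC)c(OC)c(OC)c3)c(C)c(C)cc2cc1OCc1ccccc1 | intermediate
14 | CNP0280611.0, 3-methoxy-6,7-dimethyl-5-(3,4,5-trimethoxyphenyl)naphthalen-2-ol (achiral) | COc1cc2c(-c3cc(OC)c(OC)c(OC)c3)c(C)c(C)cc2cc1O | target

Total step count: 8. Longest linear sequence: 8 steps (1 to 14).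

Steps most likely to fail

Step 6.
- **Risk:** The ring A ruthenium benzylidene may add only sluggishly to the isopropenyl group, which sits next to the branched C2 and the fully substituted C1. Intermolecular styrene coupling, catalyst decay and hydride-induced olefin migration could then compete. Premature ionisation at C1 would also scramble the geometry needed for closure.
- **Fallback:** It uses no metathesis and closes ring B at C1=C2 by reductive carbonyl coupling. It sets out from 6 and rejoins the route at 13.
- Heck arylation of commercial 3-methylbut-3-en-2-ol with 6 (Pd(OAc)2, P(o-tol)3, NaHCO3, DMF, 100 °C) should put the aryl group on the CH2 terminus. Beta-hydride elimination toward the carbinol carbon and enol tautomerisation should then give 4-[5-(benzyloxy)-4-methoxy-2-(3,4,5-trimethoxybenzoyl)phenyl]-3-methylbutan-2-one F1.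
- Intramolecular McMurry coupling of its two ketones with low-valent titanium (TiCl4, Zn, pyridine, THF, reflux, slow addition) should give 7-(benzyloxy)-6-methoxy-2,3-dimethyl-4-(3,4,5-trimethoxyphenyl)-1,2-dihydronaphthalene F2.
- Dehydrogenation with DDQ (toluene, 80 °C) should aromatise ring B to 13.

Step 5.
- **Risk:** Addition to the electron-rich, ortho-substituted diaryl ketone may be slow and reversible. Retro-allylation and re-addition through the unsubstituted CH2 terminus of the allyl unit would then erode the gamma regiochemistry.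
- **Fallback:** It reverses the order of bond formation. C1-C2 is made on an aldehyde, where gamma addition is fast and irreversible, and ring C is added last. It sets out from 2 and rejoins at 11.
- Suzuki vinylation of 2 with 7 under the conditions of step 4 should give 4-(benzyloxy)-2-ethenyl-5-methoxybenzaldehyde F3.
- Addition of 10 (THF, -78 °C) should give 1-[4-(benzyloxy)-2-ethenyl-5-methoxyphenyl]-2,3-dimethylbut-3-en-1-ol F4.
- Neutral oxidation with MnO2 (CH2Cl2, rt) should give 1-[4-(benzyloxy)-2-ethenyl-5-methoxyphenyl]-2,3-dimethylbut-3-en-1-one F5 without moving the beta,gamma double bond.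
- Reagent 4 in the presence of LaCl3·2LiCl (THF, 0 °C), which suppresses enolisation, should add to this ketone to give 11.

Step 4.
- **Risk:** Transmetalation at the bromide flanked by the aroyl group may be slow. That would leave room for loss of the vinyl donor by protodeboronation, for hydrodebromination, and for Heck-type consumption or polymerisation of the freshly formed styrene.
- **Fallback:** It uses no palladium and introduces C4 as a formyl carbon that is then methylenated. It sets out from 5 and rejoins at 8.
- Deprotonation and bromine-lithium exchange of 5 (n-BuLi, 2.2 equiv, THF, -78 °C) followed by DMF should give the hydroxy aldehyde, which closes to 6-(benzyloxy)-5-methoxy-3-(3,4,5-trimethoxyphenyl)-1,3-dihydro-2-benzofuran-1-ol F6.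
- Wittig methylenation of this lactol (Ph3PCH3Br, KOt-Bu, 3 equiv, THF, 0 °C to rt) should give [4-(benzyloxy)-2-ethenyl-5-methoxyphenyl](3,4,5-trimethoxyphenyl)methanol F7.
- MnO2 (CH2Cl2, rt) should oxidise F7 to 8.

Further compounds
F1 | step 6 | 4-[5-(benzyloxy)-4-methoxy-2-(3,4,5-trimethoxybenzoyl)phenyl]-3-methylbutan-2-one (racemic) | CC(=O)C(C)Cc1cc(OCc2ccccc2)c(OC)cc1C(=O)c1cc(OC)c(OC)c(OC)c1
F2 | step 6 | 7-(benzyloxy)-6-methoxy-2,3-dimethyl-4-(3,4,5-trimethoxyphenyl)-1,2-dihydronaphthalene (racemic) | CC1Cc2cc(OCc3ccccc3)c(OC)cc2C(c2cc(OC)c(OC)c(OC)c2)=C1C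
F3 | step 5 | 4-(benzyloxy)-2-ethenyl-5-methoxybenzaldehyde | C=Cc1cc(OCc2ccccc2)c(OC)cc1C=O
F4 | step 5 | 1-[4-(benzyloxy)-2-ethenyl-5-methoxyphenyl]-2,3-dimethylbut-3-en-1-ol (racemic diastereomer mixture) | C=Cc1cc(OCc2ccccc2)c(OC)cc1C(O)C(C)C(C)=C
F5 | step 5 | 1-[4-(benzyloxy)-2-ethenyl-5-methoxyphenyl]-2,3-dimethylbut-3-en-1-one (racemic) | C=Cc1cc(OCc2ccccc2)c(OC)cc1C(=O)C(C)C(C)=C
F6 | step 4 | 6-(benzyloxy)-5-methoxy-3-(3,4,5-trimethoxyphenyl)-1,3-dihydro-2-benzofuran-1-ol (racemic, anomer mixture) | OC1OC(c2cc(OC)c(OC)c(OC)c2)c2cc(OC)c(OCc3ccccc3)cc12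
F7 | step 4 | [4-(benzyloxy)-2-ethenyl-5-methoxyphenyl](3,4,5-trimethoxyphenyl)methanol (racemic) | C=Cc1cc(OCc2ccccc2)c(OC)cc1C(O)c1cc(OC)c(OC)c(OC)c1
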